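## Retrosynthetic overview

1. Target 19 ⇐ triacetate 18 (selective methanolysis) ⇐ triol 17 ⇐ B-alkyl Suzuki coupling of vinyl triflate diol 13 (C9) with Z-dienol 15 (C11–C16).
2. 13 ⇐ 6-keto vinyl triflate 11 by α-face C7 hydroxylation and α-face hydride delivery to C6 (6β-O, 7α-O, trans-diaxial).
3. 11 ⇐ Δ5-ene ketone 7 by enol triflation at C9 and α-face hydroboration/oxidation of Δ5 (sets 5α-H, trans-decalin).
4. 7 ⇐ ring A closed onto ring B: HAT-initiated radical cyclisation of the homoprenyl chain onto the C5 ketone of dione 5, then dehydration.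
5. 5 ⇐ key ring expansion: desymmetrising diazoethane homologation (cyclopentane → cyclohexane, brings in C8 and its methyl, sets C10) of dione 4 ⇐ 2-methylcyclopentane-1,3-dione + acrolein + isopropylidene Wittig. Ring order: B (five-membered, then expanded), then A.

Assumption: labdane numbering (C1–C20) is used in comments; compounds 5–7 are carried as C8-epimer mixtures because C8 becomes sp2 in step 6. This is a paper route, not run experimentally.

## Route

Step 1
Reactants: 1 2-methylcyclopentane-1,3-dione; 2 acrolein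
Product: 3 3-(1-methyl-2,5-dioxocyclopentyl)propanal
Conditions: H2O, rt (cat. Et3N optional)
Reagents that add atoms: none
Why: Michael addition of the acidic cyclic 1,3-dione (C-nucleophile) to acrolein gives the 2,2-disubstituted dione cleanly; no stereocentre is formed.

Step 2
Reactants: 3 3-(1-methyl-2,5-dioxocyclopentyl)propanal
Product: 4 2-methyl-2-(4-methylpent-3-en-1-yl)cyclopentane-1,3-dione
Conditions: i-PrPPh3I, n-BuLi, THF, −78 → 0 °C; then 3, −78 °C → rt
Reagents that add atoms: isopropyltriphenylphosphonium iodide, CC(C)[P+](c1ccccc1)(c1ccccc1)c1ccccc1.[I-]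
Why: Wittig olefination with a non-stabilised ylide is selective for the aldehyde over the hindered ring ketones and installs the trisubstituted alkene needed for Markovnikov HAT in step 4.

Step 3
Reactants: 4 2-methyl-2-(4-methylpent-3-en-1-yl)cyclopentane-1,3-dione
Product: 5 (2S)-2,4-dimethyl-2-(4-methylpent-3-en-1-yl)cyclohexane-1,3-dione (C4 epimers)
Conditions: diazoethane (0.95 equiv, from EtN(NO)CONH2, aq KOH, Et2O, 0 °C, dried over KOH), Sc(OTf)3 (10 mol %), chiral N,N′-dioxide ligand (12 mol %), toluene, 4 Å MS, −78 °C, slow addition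
Reagents that add atoms: N-ethyl-N-nitrosourea (diazoethane precursor), CCN(N=O)C(N)=O
Why: Proposed new method: a chiral Sc(III)–N,N′-dioxide Lewis acid binds one of the two enantiotopic carbonyls of the prochiral dione (differentiated by the methyl and homoprenyl groups on C2), diazoethane adds to that C=O to give a diazonium alkoxide, and the antiperiplanar ring CH2 (not the acyl-bearing quaternary carbon) undergoes the 1,2-shift with loss of N2, so the ring expansion inserts CH(CH3) next to one carbonyl and the carbonyl choice fixes the quaternary centre (labdane C10) as S; diazoethane is kept limiting to suppress a second insertion; the closest known reaction types are Sc(III)-catalysed asymmetric diazoalkane–ketone homologation (ring expansion) and catalytic desymmetrisation of 2,2-disubstituted cyclopentane-1,3-diones (e.g. CBS reduction).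

Step 4
Reactants: 5 (2S)-2,4-dimethyl-2-(4-methylpent-3-en-1-yl)cyclohexane-1,3-dione
Product: 6 (4aS,8aS)-4a-hydroxy-2,5,5,8a-tetramethyloctahydronaphthalen-1(2H)-one (cis-fused, 5β-OH/10β-Me; C2 epimers)
Conditions: Fe(acac)3 (30 mol %), PhSiH3 (2.5 equiv), EtOH, 60 °C
Reagents that add atoms: none
Why: HAT-initiated radical alkene–ketone cyclisation: Fe–H delivers H to C3, the tertiary C4 radical closes 6-exo onto the less hindered C5 carbonyl (the C9 carbonyl is flanked by the C8 methyl), and the alkoxy radical is reduced to the cis-fused tertiary alcohol, whose C5 configuration is erased in step 5.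

Step 5
Reactants: 6 (4aS,8aS)-4a-hydroxy-2,5,5,8a-tetramethyloctahydronaphthalen-1(2H)-one
Product: 7 (8aS)-2,5,5,8a-tetramethyl-3,5,6,7,8,8a-hexahydronaphthalen-1(2H)-one (C2 epimers)
Conditions: SOCl2, pyridine, CH2Cl2, −10 → 0 °C
Reagents that add atoms: none
Why: E2 dehydration via the chlorosulfite; C4 and C10 are quaternary, so only C6–H can be lost and the Δ5 alkene forms regiospecifically without a free C5 cation (no Wagner–Meerwein shift).

Step 6
Reactants: 7 (8aS)-2,5,5,8a-tetramethyl-3,5,6,7,8,8a-hexahydronaphthalen-1(2H)-one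
Product: 8 (8aS)-2,5,5,8a-tetramethyl-3,5,6,7,8,8a-hexahydronaphthalen-1-yl trifluoromethanesulfonate
Conditions: KHMDS, THF, −78 °C; PhNTf2, −78 → 0 °C
Reagents that add atoms: N-phenylbis(trifluoromethanesulfonimide), O=S(=O)(N(c1ccccc1)S(=O)(=O)C(F)(F)F)C(F)(F)F
Why: C8–H is the only α-hydrogen of the C9 ketone, so enolate O-triflation gives the tetrasubstituted C8=C9 enol triflate regiospecifically and both C8 epimers converge.

Step 7
Reactants: 8 (8aS)-2,5,5,8a-tetramethyl-3,5,6,7,8,8a-hexahydronaphthalen-1-yl trifluoromethanesulfonate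
Product: 11 (4aS,8aS)-2,5,5,8a-tetramethyl-4-oxo-3,4,4a,5,6,7,8,8a-octahydronaphthalen-1-yl trifluoromethanesulfonate, via 6α-alkylborane 9 (not isolated), via 6α-alcohol 10 (not isolated)
Conditions: BH3·THF, THF, 0 °C → rt; NaOH, H2O2, 0 °C; crude alcohol, Dess–Martin periodinane, NaHCO3, CH2Cl2, rt
Reagents that add atoms: hydrogen peroxide, OO; borane–THF, B.C1CCOC1 (boron only in intermediate 9)
Why: Hydroboration–oxidation then Dess–Martin oxidation: borane adds to the trisubstituted Δ5 alkene from the α-face (β-face shielded by the C10 and 4β methyls), syn-delivering H to C5 (5α-H, trans-decalin) and boron to C6, while the electron-poor tetrasubstituted vinyl triflate is inert.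

Step 8
Reactants: 11 (4aS,8aS)-2,5,5,8a-tetramethyl-4-oxo-3,4,4a,5,6,7,8,8a-octahydronaphthalen-1-yl trifluoromethanesulfonate
Product: 13 (3S,4S,4aS,8aS)-3,4-dihydroxy-2,5,5,8a-tetramethyl-3,4,4a,5,6,7,8,8a-octahydronaphthalen-1-yl trifluoromethanesulfonate, via α-ketol 12 (not isolated)
Conditions: KHMDS (1.1 equiv), THF, −78 °C; 2-(phenylsulfonyl)-3-phenyloxaziridine, −78 °C; then MeOH, NaBH4, −78 → −20 °C
Reagents that add atoms: 2-(phenylsulfonyl)-3-phenyloxaziridine (Davis reagent), O=S(=O)(c1ccccc1)N1OC1c1ccccc1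
Why: Davis enolate hydroxylation then substrate-controlled hydride reduction: the C7 dienolate (α to C6=O and allylic) is oxidised by axial attack on the open α-face (7α-OH), and borohydride attacks C6 from the α-face because the β-face is blocked by the syn-axial C10 and 4β methyls (6β-OH), giving the trans-diaxial diol; reducing in the same pot avoids α-ketol isomerisation.

Step 9
Reactants: 14 (2Z)-3-methylpent-2-en-4-yn-1-ol
Product: 15 (2Z)-3-methylpenta-2,4-dien-1-ol
Conditions: H2 (1 atm), Lindlar catalyst, quinoline, EtOAc, rt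
Reagents that add atoms: none
Why: Lindlar semi-hydrogenation reduces the terminal alkyne to the vinyl group and leaves the Z-trisubstituted alkene untouched.

Step 10
Reactants: 13 (3S,4S,4aS,8aS)-3,4-dihydroxy-2,5,5,8a-tetramethyl-3,4,4a,5,6,7,8,8a-octahydronaphthalen-1-yl trifluoromethanesulfonate; 15 (2Z)-3-methylpenta-2,4-dien-1-ol
Product: 17 (13Z)-labda-8,13-diene-6β,7α,15-triol, via bis-borane 16 (not isolated)
Conditions: 15, 9-BBN (2.2 equiv), THF, 0 °C → rt; then 13, PdCl2(dppf) (5 mol %), AsPh3 (10 mol %), K3PO4, DMF/THF/H2O, 50 °C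
Reagents that add atoms: 9-borabicyclo[3.3.1]nonane, B1C2CCCC1CCC2 (boron only in intermediate 16)
Why: 9-BBN hydroborates only the terminal vinyl group (boron on C11; the OH is tied up as the borinate), and the B-alkyl Suzuki–Miyaura coupling joins C11 to C9 with retention of the C8=C9 and 13Z geometries; the substrate has no enolisable ketone.

Step 11
Reactants: 17 (13Z)-labda-8,13-diene-6β,7α,15-triol
Product: 18 (13Z)-labda-8,13-diene-6β,7α,15-triyl triacetate
Conditions: Ac2O, DMAP, pyridine, 50 °C
Reagents that add atoms: acetic anhydride, CC(=O)OC(C)=O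
Why: DMAP-catalysed exhaustive acetylation under forcing conditions also esterifies the hindered axial 6β-OH.

Step 12
Reactants: 18 (13Z)-labda-8,13-diene-6β,7α,15-triyl triacetate
Product: 19 (13Z)-6β-acetoxylabda-8,13-diene-7α,15-diol (CNP0183298.2)
Conditions: K2CO3 (0.3 equiv), MeOH, 0 °C → rt, monitored
Reagents that add atoms: none
Why: Selective transesterification: the primary allylic (C15) and secondary allylic (C7) acetates are cleaved quickly, while the axial 6β-acetate flanked by the C10 and 4β methyls is retained; acyl migration between the trans-diaxial C6 and C7 oxygens is geometrically impossible.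

## Compound list

1 | 2-methylcyclopentane-1,3-dione | CC1C(=O)CCC1=O | starting material
2 | acrolein | C=CC=O | starting material
3 | 3-(1-methyl-2,5-dioxocyclopentyl)propanal | CC1(CCC=O)C(=O)CCC1=O | intermediate
4 | 2-methyl-2-(4-methylpent-3-en-1-yl)cyclopentane-1,3-dione | CC1(CCC=C(C)C)C(=O)CCC1=O | intermediate
5 | (2S)-2,4-dimethyl-2-(4-methylpent-3-en-1-yl)cyclohexane-1,3-dione (C4 epimers) | CC1CCC(=O)[C@](C)(CCC=C(C)C)C1=O | intermediate
6 | (4aS,8aS)-4a-hydroxy-2,5,5,8a-tetramethyloctahydronaphthalen-1(2H)-one (cis-fused; C2 epimers) | O=C1C(C)CC[C@]2(O)C(C)(C)CCC[C@]12C | intermediate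
7 | (8aS)-2,5,5,8a-tetramethyl-3,5,6,7,8,8a-hexahydronaphthalen-1(2H)-one (C2 epimers) | CC1CC=C2C(C)(C)CCC[C@]2(C)C1=O | intermediate
8 | (8aS)-2,5,5,8a-tetramethyl-3,5,6,7,8,8a-hexahydronaphthalen-1-yl trifluoromethanesulfonate | CC1=C(OS(=O)(=O)C(F)(F)F)[C@@]2(C)CCCC(C)(C)C2=CC1 | intermediate
9 | 6α-boryl adduct of 8 (drawn as monoalkylborane; 5α-H) | B[C@H]1CC(C)=C(OS(=O)(=O)C(F)(F)F)[C@@]2(C)CCCC(C)(C)[C@H]12 | intermediate (not isolated)
10 | (4S,4aS,8aS)-4-hydroxy-2,5,5,8a-tetramethyl-3,4,4a,5,6,7,8,8a-octahydronaphthalen-1-yl trifluoromethanesulfonate (6α-OH) | O[C@H]1CC(C)=C(OS(=O)(=O)C(F)(F)F)[C@@]2(C)CCCC(C)(C)[C@H]12 | intermediate (not isolated)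
11 | (4aS,8aS)-2,5,5,8a-tetramethyl-4-oxo-3,4,4a,5,6,7,8,8a-octahydronaphthalen-1-yl trifluoromethanesulfonate | O=C1CC(C)=C(OS(=O)(=O)C(F)(F)F)[C@@]2(C)CCCC(C)(C)[C@H]12 | intermediate
12 | (3S,4aS,8aS)-3-hydroxy-2,5,5,8a-tetramethyl-4-oxo-3,4,4a,5,6,7,8,8a-octahydronaphthalen-1-yl trifluoromethanesulfonate (7α-OH) | O=C1[C@@H](O)C(C)=C(OS(=O)(=O)C(F)(F)F)[C@@]2(C)CCCC(C)(C)[C@H]12 | intermediate (not isolated)
13 | (3S,4S,4aS,8aS)-3,4-dihydroxy-2,5,5,8a-tetramethyl-3,4,4a,5,6,7,8,8a-octahydronaphthalen-1-yl trifluoromethanesulfonate (6β,7α-diol) | O[C@@H]1[C@@H](O)C(C)=C(OS(=O)(=O)C(F)(F)F)[C@@]2(C)CCCC(C)(C)[C@H]12 | intermediate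
14 | (2Z)-3-methylpent-2-en-4-yn-1-ol | C#C/C(C)=C\CO | starting material
15 | (2Z)-3-methylpenta-2,4-dien-1-ol | C=C/C(C)=C\CO | intermediate
16 | 9-[(3Z)-5-(9-borabicyclo[3.3.1]nonan-9-yloxy)-3-methylpent-3-en-1-yl]-9-borabicyclo[3.3.1]nonane | B1(CC/C(C)=C\COB2C3CCCC2CCC3)C2CCCC1CCC2 | intermediate (not isolated)
17 | (13Z)-labda-8,13-diene-6β,7α,15-triol (5S,6S,7S,10S) | O[C@@H]1[C@@H](O)C(C)=C(CC/C(C)=C\CO)[C@@]2(C)CCCC(C)(C)[C@H]12 | intermediate
18 | (13Z)-labda-8,13-diene-6β,7α,15-triyl triacetate | CC(=O)O[C@@H]1[C@@H](OC(C)=O)C(C)=C(CC/C(C)=C\COC(C)=O)[C@@]2(C)CCCC(C)(C)[C@H]12 | intermediate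
19 | (13Z)-6β-acetoxylabda-8,13-diene-7α,15-diol; (1S,2S,4aS,8aS)-2-hydroxy-4-[(3Z)-5-hydroxy-3-methylpent-3-en-1-yl]-3,4a,8,8-tetramethyl-1,2,4a,5,6,7,8,8a-octahydronaphthalen-1-yl acetate | CC(=O)O[C@@H]1[C@@H](O)C(C)=C(CC/C(C)=C\CO)[C@@]2(C)CCCC(C)(C)[C@H]12 | target

## Step count and risks

Total step count: 12. Longest linear sequence: 11 (steps 1–8 and 10–12; step 9 is the side-chain branch).

Three steps most likely to fail:

Step 3 (the proposed new desymmetrising ring expansion: enantioselectivity, and a second insertion into the remaining C5 carbonyl). The fallback sets out from 4 and uses known chemistry only. CBS mono-reduction of the prochiral dione (an established desymmetrisation of 2,2-disubstituted cyclopentane-1,3-diones) gives the hydroxy ketone (2R)-3-hydroxy-2-methyl-2-(4-methylpent-3-en-1-yl)cyclopentan-1-one F1. Fe(acac)3/PhSiH3 HAT cyclisation onto its single remaining ketone gives the cis-fused hydrindane diol F2. Dess–Martin oxidation of the secondary alcohol gives the hydroxy hydrindanone F3. Achiral Sc(OTf)3-promoted diazoethane homologation of this single α-quaternary cyclopentanone (ring CH2 migrates) then expands the ring, and the route is rejoined at 6.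

Step 4 (competition between the C5 and C9 carbonyls for the tertiary radical). The fallback sets out from 5. Kinetic enolisation of the less hindered C5 ketone toward C6 (LiHMDS, −78 °C) protects it in situ as its lithium enolate; DIBAL-H then reduces the free C9 ketone, and work-up gives the hydroxy ketone F4. The same HAT cyclisation, now with only one ketone, gives the bicyclic diol F5. Dess–Martin oxidation of the secondary C9 alcohol brings the route back at 6.

Step 12 (selectivity of partial deacetylation). The fallback sets out from triol 17 and differentiates the hydroxyls by protection instead of by deacylation. TESCl/imidazole (DMF, 0 °C) silylates the primary C15 and the allylic C7 hydroxyls and leaves the hindered axial 6β-OH free, giving the 7,15-bis(triethylsilyl) ether F6. Ac2O/DMAP acetylates the 6β-OH to the 6β-acetate 7,15-bis(triethylsilyl) ether F7. HF·pyridine in THF removes both silyl groups, and the route comes back at 19.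

## Further compounds

F1 | step 3 | (2R)-3-hydroxy-2-methyl-2-(4-methylpent-3-en-1-yl)cyclopentan-1-one (carbinol configuration not relevant) | OC1CCC(=O)[C@]1(C)CCC=C(C)C
F2 | step 3 | cis-fused 4,4,7a-trimethyloctahydro-1H-indene-1,3a-diol (ring-fusion OH cis to the angular methyl; C1 carbinol configuration not relevant) | OC1CC[C@]2(O)C(C)(C)CCC[C@]12C
F3 | step 3 | (3aS,7aS)-3a-hydroxy-4,4,7a-trimethyloctahydro-1H-inden-1-one | O=C1CC[C@]2(O)C(C)(C)CCC[C@]12C
F4 | step 4 | 3-hydroxy-2,4-dimethyl-2-(4-methylpent-3-en-1-yl)cyclohexan-1-one (quaternary centre as in 5; C3 and C4 epimers) | CC1CCC(=O)[C@](C)(CCC=C(C)C)C1O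
F5 | step 4 | cis-fused 2,5,5,8a-tetramethyldecahydronaphthalene-1,4a-diol (ring-fusion OH cis to the angular methyl; C1 and C2 epimers) | CC1CC[C@]2(O)C(C)(C)CCC[C@]2(C)C1O
F6 | step 12 | (13Z)-7α,15-bis(triethylsilyloxy)labda-8,13-dien-6β-ol | O[C@@H]1[C@@H](O[Si](CC)(CC)CC)C(C)=C(CC/C(C)=C\CO[Si](CC)(CC)CC)[C@@]2(C)CCCC(C)(C)[C@H]12
F7 | step 12 | (13Z)-7α,15-bis(triethylsilyloxy)labda-8,13-dien-6β-yl acetate | CC(=O)O[C@@H]1[C@@H](O[Si](CC)(CC)CC)C(C)=C(CC/C(C)=C\CO[Si](CC)(CC)CC)[C@@]2(C)CCCC(C)(C)[C@H]12
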